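Count the free catalyst before anything else.

the same everywhere: catalyst 0.5 mol%; added ligand 0.21 mM
- ash: substrate 26 mM; time 3.0 h; a closed flask charged with all of it at once and left for 3.0 h
- oak: substrate 26 mM (fed, over 2.40 h); time 3.0 h; a stirred flask in which substrate is dosed at a steady rate over 2.40 h without added volume, worked up at 3.0 h
- maple: substrate 26 mM; one stirred flow tank at steady state, fed with the mixture as stated, mean residence time 3.0 h

    catalyst + intermediate → catalyst + target (k1 = 33 /M/min)
    substrate → intermediate (k2 = 0.0089 /min)
    catalyst + target → catalyst + over-reaction product (k3 = 5.7 /M/min)
    catalyst + added ligand ⇌ idle complex, settled at all times (K4 = 1200 /M)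

* the set-up with the highest amount of intermediate at the outlet or at the end, in percent of the substrate put in ("none" if the first two lie within 2 percentage points) (ash / oak / maple / none)
* amount of intermediate at the outlet or at the end, in percent of the substrate put in, ash
* amount of intermediate at the outlet or at the end, in percent of the substrate put in, oak
* amount of intermediate at the outlet or at the end, in percent of the substrate put in, maple

- the stated concentrations are those of everything mixed, before any reaction; amounts are the same in each set-up
- the feed brings no volume worth counting
- run time (ash): 3.0 h

No arrow makes or spends catalyst, and the added ligand is the one partner that binds it, so I expect one free level through each run. With 0.130 mM of catalyst charged, I solve the balance together with the counts of catalyst and ligand. That leaves 0.106 mM free. Multiplied by 33 /M/min, this gives 0.00351 /min, the loss constant: the pseudo-first-order rate constant at which free catalyst removes intermediate. Substrate goes at 0.0089 /min, which is faster.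

Every parcel of substrate now follows one curve of age, made at the one constant and lost at the other. Ash is a single parcel, aged 3.0 h, and holds 54.5%. The maple tank, solved at steady state, holds 37.7%.

Oak has two ways. Its parcels are aged from 0.600 h to 3.0 h. Taken as one parcel of mean age 1.80 h, oak holds 49.9%. Averaging the curve over the dosing gives 46.7%. They part by 3.2 percentage points, so one cheats. The youngest parcel stands at 25.7% and the oldest at 54.5%. Their mean, 40.1%, lies below the mean-age value. The curve bends, so the mean age overstates, and I commit to the average. Ash leads.

The forecast names ash, with 54.5% in ash, 46.7% in oak and 37.7% in maple. Its ground: “dosing delays formation and the flow tank's mixing leaves more substrate unconverted”. My figures match.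

The simulation gives ash: 54.5% in ash, 46.7% in oak, 37.7% in maple. The forecast stands.

In oak, the half-life of substrate by its conversion into intermediate at 1.90 h is 1.3 h, shorter than the 3.3 h of intermediate by its conversion into target at 3.00 h, which is ln(2) over the loss constant, 3.29 h. Oak ends with intermediate as its largest pool at 46.7%, with 41% of the substrate still there.

A neighbour of oak takes 44 mM of substrate, so catalyst rises to 0.220 mM while the ligand stays as it was. The balance then gives a loss constant of 0.00602 /min, and the average gives 40.0%. The computed result is 40.0%.

(The rate constants were set for the occasion; the rest is arithmetic.)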